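I decided to count Q before anything else, since the average asked for divides by the chains begun.

X 0.40 M (fed, over 5.0 h); L 0.200 M; Q 9.2 mM; G 10 mM; time 40 h

- average number of monomer units in a chain (chains begun, living or dead) at 40 h
- part of the X that has reacted at 40 h

    X + Q → E + J (k1 = 0.90 L mol⁻¹ h⁻¹)
    Q + G → Q.G (k2 = 10000 L mol⁻¹ h⁻¹)
    X + E → J + E, rate k3*[E]*[X] (k3 = 74 L mol⁻¹ h⁻¹)
    L + X → L.X (k4 = 0.50 L mol⁻¹ h⁻¹)

Each Q that meets X begins a chain; each Q that meets G ends as Q.G. What looked wrong was this: the flask held 9.2 mM of Q, and G stood 0.800 mM above it. That is the margin, G charged less Q charged, and it looked far too thin to hold back so much Q.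

So I set the two fates of Q side by side as lifetimes.

Lifetime of Q against G, at the charge of G: 0.0100 h

Lifetime of Q against X, even with the whole charge of X present: 2.78 h

The second is far longer than the first, so Q and G cancel one for one, with Q the limiting reagent, and the margin is what G keeps. The last of Q then fades on a lifetime set by the margin, while X is still being fed at 0.0800 M h⁻¹.

Lifetime of that tail, one over the constant of Q + G times the margin: 0.125 h

X fed by then: 0.0100 M

Chains, the constant of X + Q times feed rate times margin times that lifetime squared: 9.00 × 10⁻⁷ M

This rough tail gives a size only, but it is far below the Q charged.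

The forecast gave 655 and 49.6 %, reasoning: “G wipes out nearly all the Q within minutes, before much X has been fed”. It counted about 1.2 µM of chains; I had 9.00 × 10⁻⁷ M.

The simulation gave an average chain of 654 units and 49.6 % of X reacted.

At 40.0 h the flask kept 8.0 % of its G, which is 0.801 mM, as much as the margin, with Q at 0 % and living ends at 1.20 × 10⁻⁶ M. In the flask with 0.0060 M of G the margin changes sign: Q stands 3.20 mM above G. At 40.0 h that flask held 0.00270 M of living ends and 0.496 mM of unbound Q, together 3.20 mM, with an average chain of 100 units.

(Its constants are invented.)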